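## Retrosynthetic overview

1. Target 22 comes from ynolide 21 by syn semihydrogenation (C2=C3, Z); 21 comes from trihydroxy ynoic acid 19 by lactonisation on 21-OH, the only ring made in the synthesis.
2. 19 comes from bis-epoxide 14 and methyl propiolate 15 (C3–C4 bond; opening of the terminal oxirane unveils 5-OH).
3. Key step, C7–C8: trans-lithiated (S,S)-diepoxybutane 10 (an oxiranyl anion) displaces chloride from C8 of α-chloroboronate 9 by a 1,2-boronate shift, then C–B becomes C–OH. C5 and C6 come from 10, C7 from the trans-lithiation, C8 from the boron auxiliary.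
4. 9 comes from Matteson homologation of boronate 7, made by hydroboration of TES ether 5, itself from an undecenyl Grignard reagent and (R)-propylene oxide (C21).
5. Ring order: the C6–C7 oxirane is bought with 10 and carried through untouched; the 22-membered lactone is closed in step 8.

Assumption: "CIML C" is taken to be exactly the structure of the given SMILES, and (2S,3S)-1,2:3,4-diepoxybutane 10 is taken as a purchasable building block (otherwise three routine operations from diethyl L-tartrate).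

## Route

Step 1
Reactants: 1 11-bromo-1-undecene; 2 (R)-2-methyloxirane
Product: 4 (R)-tetradec-13-en-2-ol, via Grignard reagent 3 (not isolated)
Conditions: Mg, THF, 40 °C; then CuI (10 mol%), 2, −30 → 0 °C
Reagents that add atoms: none
Why: Copper-catalysed Grignard opening of a terminal epoxide (SN2 at the CH2 carbon), so the (R) centre of 2 is carried unchanged into the carbinol that becomes C21.

Step 2
Reactants: 4 (R)-tetradec-13-en-2-ol
Product: 5 (R)-triethyl(tetradec-13-en-2-yloxy)silane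
Conditions: TESCl, imidazole, CH2Cl2, 0 → 23 °C
Reagents that add atoms: triethylsilyl chloride, CC[Si](Cl)(CC)CC
Why: Standard silyl ether formation; the TES group survives the organometallic steps and is later removed by dilute acid without a step of its own.

Step 3
Reactants: 5 (R)-triethyl(tetradec-13-en-2-yloxy)silane
Product: 7 (−)-pinanediol [(13R)-13-(triethylsilyloxy)tetradecyl]boronate, via catechol boronate 6 (not isolated)
Conditions: catecholborane, RhCl(PPh3)3 (1 mol%), THF, 23 °C; then (1R,2R,3S,5R)-(−)-pinanediol, 23 °C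
Reagents that add atoms: catecholborane, B1Oc2ccccc2O1; (1R,2R,3S,5R)-(−)-pinanediol, C[C@]1(O)[C@@H](O)C[C@H]2C[C@@H]1C2(C)C
Why: Rh-catalysed anti-Markovnikov hydroboration of the terminal alkene, then transesterification to the far more stable pinanediol ester, which installs the chiral director for step 4.

Step 4
Reactants: 7 (−)-pinanediol [(13R)-13-(triethylsilyloxy)tetradecyl]boronate
Product: 9 (−)-pinanediol [(1R,14R)-1-chloro-14-(triethylsilyloxy)pentadecyl]boronate, via dichloromethyl borate 8 (not isolated)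
Conditions: CH2Cl2, n-BuLi, THF, −100 °C; then 7; ZnCl2, −100 → 23 °C
Reagents that add atoms: dichloromethane, ClCCl
Why: Matteson asymmetric homologation: LiCHCl2 adds to boron and the ZnCl2-promoted 1,2-shift expels the chloride selected by (−)-pinanediol, setting the (1R) chloro centre (the future C8) with high diastereocontrol.

Step 5
Reactants: 9 (−)-pinanediol [(1R,14R)-1-chloro-14-(triethylsilyloxy)pentadecyl]boronate; 10 (2S,3S)-1,2:3,4-diepoxybutane
Product: 14 (1S,14R)-1-[(2R,3R)-3-[(2S)-oxiran-2-yl]oxiran-2-yl]-14-(triethylsilyloxy)pentadecan-1-ol, via oxiranyllithium 11 (not isolated), via borate complex 12 (not isolated), via boronic ester 13 (not isolated)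
Conditions: 10 (1.5 equiv), s-BuLi (1.3 equiv), (−)-sparteine, Et2O–hexane, −90 °C; then 9 (1.0 equiv), −90 → 23 °C; then NaBO3·4H2O, THF–H2O, 0 → 23 °C
Reagents that add atoms: sodium perborate, B(=O)O[O-].[Na+]
Why: Proposed new method: s-BuLi/sparteine removes, from one of the two equivalent terminal oxiranes of C2-symmetric 10, the ring hydrogen trans to the substituent to give the configurationally stable oxiranyl anion 11, which adds to boron of 9 and then migrates from boron to C8 with loss of chloride (retention at the migrating C7, which fixes the trans oxirane, and inversion at C8, so the 1R chloride becomes the 8S carbinol after C–B oxidation with retention), thereby joining an epoxide carbon and a chlorine-bearing carbon that are both electrophilic in their native state; the closest known reaction types are s-BuLi/diamine lithiation–electrophile trapping of terminal epoxides, boronate complexes of lithiated epoxides, and Matteson substitution of α-chloroboronic esters by α-alkoxy organolithiums, and the untested points are the migratory aptitude of the oxiranyl group and the survival of β-boryl epoxide 13 until oxidation.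

Step 6
Reactants: 14 (1S,14R)-1-[(2R,3R)-3-[(2S)-oxiran-2-yl]oxiran-2-yl]-14-(triethylsilyloxy)pentadecan-1-ol; 15 methyl propiolate
Product: 17 methyl (5S,6R,7R,8S,21R)-6,7-epoxy-5,8-dihydroxy-21-(triethylsilyloxy)docos-2-ynoate, via lithium acetylide 16 (not isolated)
Conditions: 15 (3 equiv), n-BuLi, THF, −78 °C; BF3·OEt2 (3 equiv); then 14, −78 °C; NH4Cl quench
Reagents that add atoms: none
Why: BF3-mediated alkynylation of an epoxide (Yamaguchi–Hirao type): the acetylide attacks the unsubstituted C4 terminus of the terminal oxirane, leaving the hindered, electron-poor trans-disubstituted oxirane intact and revealing the 5-OH centre inherited from 10.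

Step 7
Reactants: 17 methyl (5S,6R,7R,8S,21R)-6,7-epoxy-5,8-dihydroxy-21-(triethylsilyloxy)docos-2-ynoate
Product: 19 (5S,6R,7R,8S,21R)-6,7-epoxy-5,8,21-trihydroxydocos-2-ynoic acid, via lithium carboxylate 18 (not isolated)
Conditions: LiOH, THF–H2O, 0 °C, 30 min; then 1 M HCl to pH 2, 23 °C, 1–2 h
Reagents that add atoms: lithium hydroxide, [Li+].[OH-]
Why: Saponification of the activated ynoate is fast at 0 °C and the acidic quench cleaves the TES ether; the linear alkyne prevents lactonisation onto 5-OH, and the trans oxirane is the favoured Payne isomer, so brief base exposure is tolerated.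

Step 8
Reactants: 19 (5S,6R,7R,8S,21R)-6,7-epoxy-5,8,21-trihydroxydocos-2-ynoic acid
Product: 21 (5S,6R,7R,8S,21R)-6,7-epoxy-5,8-dihydroxydocos-2-yn-21-olide, via mixed anhydride 20 (not isolated)
Conditions: 2-methyl-6-nitrobenzoic anhydride (MNBA), DMAP, Et3N, CH2Cl2, slow addition to 1 mM, 23 °C
Reagents that add atoms: none
Why: Shiina macrolactonisation under high dilution: only 21-OH can reach the activated carboxyl, because lactones onto 5-OH or 8-OH would be six- or nine-membered rings containing the C≡C unit, and acylation proceeds with retention at C21.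

Step 9
Reactants: 21 (5S,6R,7R,8S,21R)-6,7-epoxy-5,8-dihydroxydocos-2-yn-21-olide
Product: 22 CIML C [(2Z,5S,6R,7R,8S,21R)-6,7-epoxy-5,8-dihydroxydocos-2-en-21-olide]
Conditions: H2 (1 atm), Pd/CaCO3 poisoned with Pb(OAc)2, quinoline, EtOAc, 23 °C
Reagents that add atoms: none
Why: Lindlar-type syn semihydrogenation of the ynoate on poisoned palladium gives the (Z)-enoate under neutral conditions, leaving the oxirane and hydroxyls untouched and avoiding base that would translactonise to the δ-lactone.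

## Compound list

1 | 11-bromo-1-undecene | C=CCCCCCCCCCBr | starting material
2 | (R)-2-methyloxirane, (R)-propylene oxide | C[C@@H]1CO1 | starting material
3 | undec-10-enylmagnesium bromide | C=CCCCCCCCCC[Mg]Br | intermediate (not isolated)
4 | (R)-tetradec-13-en-2-ol | C[C@@H](O)CCCCCCCCCCC=C | intermediate
5 | (R)-triethyl(tetradec-13-en-2-yloxy)silane | C[C@@H](O[Si](CC)(CC)CC)CCCCCCCCCCC=C | intermediate
6 | 2-[(13R)-13-(triethylsilyloxy)tetradecyl]-1,3,2-benzodioxaborole | C[C@@H](O[Si](CC)(CC)CC)CCCCCCCCCCCCB1Oc2ccccc2O1 | intermediate (not isolated)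
7 | (−)-pinanediol [(13R)-13-(triethylsilyloxy)tetradecyl]boronate | C[C@@H](O[Si](CC)(CC)CC)CCCCCCCCCCCCB1O[C@H]2C[C@H]3C[C@H](C3(C)C)[C@@]2(C)O1 | intermediate
8 | lithium (dichloromethyl)borate complex of 7 | [Li+].C[C@@H](O[Si](CC)(CC)CC)CCCCCCCCCCCC[B-]1(C(Cl)Cl)O[C@H]2C[C@H]3C[C@H](C3(C)C)[C@@]2(C)O1 | intermediate (not isolated)
9 | (−)-pinanediol [(1R,14R)-1-chloro-14-(triethylsilyloxy)pentadecyl]boronate | C[C@@H](O[Si](CC)(CC)CC)CCCCCCCCCCCC[C@H](Cl)B1O[C@H]2C[C@H]3C[C@H](C3(C)C)[C@@]2(C)O1 | intermediate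
10 | (2S,3S)-1,2:3,4-diepoxybutane, (2S,2'S)-2,2'-bioxirane | C1O[C@@H]1[C@@H]1CO1 | starting material
11 | [(2R,3S)-3-[(2S)-oxiran-2-yl]oxiran-2-yl]lithium (lithium trans to the oxiranyl substituent) | [Li][C@H]1O[C@@H]1[C@@H]1CO1 | intermediate (not isolated)
12 | lithium borate complex formed from 9 and 11 | [Li+].C[C@@H](O[Si](CC)(CC)CC)CCCCCCCCCCCC[C@H](Cl)[B-]1([C@H]4O[C@@H]4[C@@H]4CO4)O[C@H]2C[C@H]3C[C@H](C3(C)C)[C@@]2(C)O1 | intermediate (not isolated)
13 | (−)-pinanediol [(1S,14R)-1-[(2R,3S)-3-[(2S)-oxiran-2-yl]oxiran-2-yl]-14-(triethylsilyloxy)pentadecyl]boronate | C[C@@H](O[Si](CC)(CC)CC)CCCCCCCCCCCC[C@H](B1O[C@H]2C[C@H]3C[C@H](C3(C)C)[C@@]2(C)O1)[C@H]1O[C@@H]1[C@@H]1CO1 | intermediate (not isolated)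
14 | (1S,14R)-1-[(2R,3R)-3-[(2S)-oxiran-2-yl]oxiran-2-yl]-14-(triethylsilyloxy)pentadecan-1-ol | C[C@@H](O[Si](CC)(CC)CC)CCCCCCCCCCCC[C@H](O)[C@H]1O[C@@H]1[C@@H]1CO1 | intermediate
15 | methyl propiolate (methyl prop-2-ynoate) | C#CC(=O)OC | starting material
16 | methyl 3-lithioprop-2-ynoate | [Li]C#CC(=O)OC | intermediate (not isolated)
17 | methyl (5S,6R,7R,8S,21R)-6,7-epoxy-5,8-dihydroxy-21-(triethylsilyloxy)docos-2-ynoate | C[C@@H](O[Si](CC)(CC)CC)CCCCCCCCCCCC[C@H](O)[C@H]1O[C@@H]1[C@@H](O)CC#CC(=O)OC | intermediate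
18 | lithium (5S,6R,7R,8S,21R)-6,7-epoxy-5,8-dihydroxy-21-(triethylsilyloxy)docos-2-ynoate | [Li+].C[C@@H](O[Si](CC)(CC)CC)CCCCCCCCCCCC[C@H](O)[C@H]1O[C@@H]1[C@@H](O)CC#CC(=O)[O-] | intermediate (not isolated)
19 | (5S,6R,7R,8S,21R)-6,7-epoxy-5,8,21-trihydroxydocos-2-ynoic acid | C[C@@H](O)CCCCCCCCCCCC[C@H](O)[C@H]1O[C@@H]1[C@@H](O)CC#CC(=O)O | intermediate
20 | mixed anhydride of 19 with 2-methyl-6-nitrobenzoic acid | C[C@@H](O)CCCCCCCCCCCC[C@H](O)[C@H]1O[C@@H]1[C@@H](O)CC#CC(=O)OC(=O)c1c(C)cccc1[N+](=O)[O-] | intermediate (not isolated)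
21 | (5S,6R,7R,8S,21R)-6,7-epoxy-5,8-dihydroxydocos-2-yn-21-olide (22-membered ynolide) | C[C@@H]1CCCCCCCCCCCC[C@H](O)[C@H]2O[C@@H]2[C@@H](O)CC#CC(=O)O1 | intermediate
22 | CIML C, (2Z,5S,6R,7R,8S,21R)-6,7-epoxy-5,8-dihydroxydocos-2-en-21-olide | C[C@@H]1CCCCCCCCCCCC[C@H](O)[C@H]2O[C@@H]2[C@@H](O)C/C=C\C(=O)O1 | target

## Step count and risks

Total steps: 9. Longest linear sequence: 9 (1 → 22; 10 and 15 are bought and enter at steps 5 and 6).

Steps most likely to fail:

Step 5. The oxiranyl-to-carbon boronate shift is untested, and boronic ester 13 could ring-open by β-elimination before it is oxidised. The fallback sets out from 5, keeps 11 as the nucleophile and changes the electrophile to an aldehyde. Linear hydroformylation of 5 (Rh(acac)(CO)2, Xantphos, CO/H2) gives (R)-14-(triethylsilyloxy)pentadecanal F1. Addition of 11 to F1 at −90 °C gives 14 together with the (1R) epimer of 14 F2, about 1:1, separated on silica. F2 is inverted by Mitsunobu esterification (4-nitrobenzoic acid, PPh3, DIAD) to the 4-nitrobenzoate of 14 F3, and brief methanolysis (K2CO3, MeOH, 0 °C) gives 14, where the route is rejoined.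

Step 6. The free 8-OH and the second oxirane are exposed to BF3·OEt2, and the lithiated propiolate is thermally fragile. The fallback sets out from 14 and takes the hydroxyl out of play first: TESCl/imidazole gives the 8-O-TES ether of 14 F4, alkynylation with 16/BF3·OEt2 gives the 8-O-TES ether of 17 F5, and the step 7 conditions, passing through the lithium carboxylate of F5 F6, strip both TES groups and return to the route at 19.

Step 8. An unprotected trihydroxy ynoic acid is activated in the presence of DMAP, so oligomers or conjugate addition to the ynoate are possible. The fallback sets out from 17 and cyclises a protected seco acid instead: TBSOTf/2,6-lutidine gives the 5,8-bis-O-TBS ether of 17 F7; LiOH then HCl (pH 2) gives, via the lithium carboxylate of F7 F8, the 5,8-bis-O-TBS seco acid F9 with only 21-OH free; MNBA/DMAP closes it through the mixed anhydride of F9 F10 to the 5,8-bis-O-TBS ynolide F11; HF·pyridine in THF removes both TBS groups and returns to the route at 21.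

Further compounds

F1 | step 5 | (R)-14-(triethylsilyloxy)pentadecanal | C[C@@H](O[Si](CC)(CC)CC)CCCCCCCCCCCCC=O
F2 | step 5 | (1R) epimer of 14, (1R,14R)-1-[(2R,3R)-3-[(2S)-oxiran-2-yl]oxiran-2-yl]-14-(triethylsilyloxy)pentadecan-1-ol | C[C@@H](O[Si](CC)(CC)CC)CCCCCCCCCCCC[C@@H](O)[C@H]1O[C@@H]1[C@@H]1CO1
F3 | step 5 | 4-nitrobenzoate of 14 (configuration as in 14) | C[C@@H](O[Si](CC)(CC)CC)CCCCCCCCCCCC[C@H](OC(=O)c1ccc(cc1)[N+](=O)[O-])[C@H]1O[C@@H]1[C@@H]1CO1
F4 | step 6 | 8-O-TES ether of 14 (configuration as in 14) | C[C@@H](O[Si](CC)(CC)CC)CCCCCCCCCCCC[C@H](O[Si](CC)(CC)CC)[C@H]1O[C@@H]1[C@@H]1CO1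
F5 | step 6 | 8-O-TES ether of 17 (configuration as in 17) | C[C@@H](O[Si](CC)(CC)CC)CCCCCCCCCCCC[C@H](O[Si](CC)(CC)CC)[C@H]1O[C@@H]1[C@@H](O)CC#CC(=O)OC
F6 | step 6 | lithium carboxylate of F5 | [Li+].C[C@@H](O[Si](CC)(CC)CC)CCCCCCCCCCCC[C@H](O[Si](CC)(CC)CC)[C@H]1O[C@@H]1[C@@H](O)CC#CC(=O)[O-]
F7 | step 8 | 5,8-bis-O-TBS ether of 17 (configuration as in 17) | C[C@@H](O[Si](CC)(CC)CC)CCCCCCCCCCCC[C@H](O[Si](C)(C)C(C)(C)C)[C@H]1O[C@@H]1[C@@H](O[Si](C)(C)C(C)(C)C)CC#CC(=O)OC
F8 | step 8 | lithium carboxylate of F7 | [Li+].C[C@@H](O[Si](CC)(CC)CC)CCCCCCCCCCCC[C@H](O[Si](C)(C)C(C)(C)C)[C@H]1O[C@@H]1[C@@H](O[Si](C)(C)C(C)(C)C)CC#CC(=O)[O-]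
F9 | step 8 | 5,8-bis-O-TBS seco acid (5,8-bis-O-TBS ether of 19) | C[C@@H](O)CCCCCCCCCCCC[C@H](O[Si](C)(C)C(C)(C)C)[C@H]1O[C@@H]1[C@@H](O[Si](C)(C)C(C)(C)C)CC#CC(=O)O
F10 | step 8 | mixed anhydride of F9 with 2-methyl-6-nitrobenzoic acid | C[C@@H](O)CCCCCCCCCCCC[C@H](O[Si](C)(C)C(C)(C)C)[C@H]1O[C@@H]1[C@@H](O[Si](C)(C)C(C)(C)C)CC#CC(=O)OC(=O)c1c(C)cccc1[N+](=O)[O-]
F11 | step 8 | 5,8-bis-O-TBS ynolide (5,8-bis-O-TBS ether of 21) | C[C@@H]1CCCCCCCCCCCC[C@H](O[Si](C)(C)C(C)(C)C)[C@H]2O[C@@H]2[C@@H](O[Si](C)(C)C(C)(C)C)CC#CC(=O)O1
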